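The readings are simulated from invented constants, and the scatter is random.

A flat curve invites the word equilibrium, and that is the pitfall in your hunch that more reagent will push flask epsilon on.

| setting | epsilon | alpha | flask |
|---|---|---|---|
| substrate | 20 mM | 20 mM | 20 mM |
| reagent | 24 mM | 24 mM | 24.0 mM |
| initiator | 1 mM | 0.67 mM | 1.0 mM |
| temperature | 0 °C | 6 °C | 0 °C |
| remark | the very flask that is asked about, followed so far | run made earlier |  |
| time |  |  | 40 h |

- epsilon (time / h: target / %, substrate / %): 6.00: 14.3, 68.9; 12.0: 14.0, 69.2; 20.0: 14.8, 68.7; 25.0: 13.9, 68.9; 30.0: 14.2, 69.3; 40.0: 14.3, 69.2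
- alpha (time / min: target / %, substrate / %): 8.00: 6.4, 93.0; 15.0: 8.4, 88.9; 25.0: 9.9, 84.5; 30.0: 11.1, 84.1; 40.0: 11.1, 82.3; 50.0: 12.8, 80.9

(readings scatter by 0.5 percentage points)

- Friday's: change nothing and wait 40 h more
- Saturday's: at 40 h take out 90% of the by-product then present, then wait 40 h
- Wednesday's: at 40 h raise the temperature by 10 K, then wait 40 h
- Monday's: at 40 h add reagent, 50.0% of the amount charged, then wait 40 h

1. target, in percent of the substrate first charged, at 40 h
2. the remedy with the largest gain of target, or "none" below 2 percentage points (Friday's / Saturday's / Wednesday's / Monday's / none)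
3. target present, in percent of the substrate first charged, after Friday's
4. target present, in percent of the substrate first charged, after Monday's

- the volume of additions can be left aside
- the numbers in the tables scatter by 0.5 percentage points (one standard deviation)

Flask epsilon stands flat from 6.00 h to 40.0 h, so we ask which concentration sets the order of its rate. So we hold the substrate lost against the initiator charged:

  substrate left, mean of the epsilon readings = 69.0%

  chain yield = share of substrate lost × substrate charge / initiator charge = 6.19

The chain yield, millimoles of substrate lost per millimole of initiator charged, is our working quantity. The substrate lost in epsilon is more than the initiator charged, which suggests chains started by the initiator, with a rate that follows the initiator and ends with it. Alpha, with less initiator but also warmer at 6 °C, gives 5.70 at its last reading, 50.0 min, so, with the warmth left aside, the loss seems to go with the initiator charge. We therefore take the initiator in epsilon to have died, and we expect the mean target, 14.3%, to hold now and after Friday's, Saturday's and Monday's. But more substrate is lost than target appears, by 17 percentage points. Something unread holds that gap, and warmth might move it, so we name Wednesday's, without a size.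

The forecast, which parts from us on the remedy, gives 14.2% now, 14.2% after Friday's, 14.2% after Monday's and best none: “This points to the initiator dying, not to equilibrium”.

The flask gives 14.5% now, 14.5% after Friday's, 14.5% after Monday's, and best Wednesday's, with a gain of 6.1 points.

    initiator → 2 initiating radical (k = 1.00 h⁻¹, Ea = 87.0 kJ mol⁻¹)
    substrate + initiating radical → capped initiator + first chain carrier (k = 84000 M⁻¹ s⁻¹, Ea = 25.0 kJ mol⁻¹)
    reagent + first chain carrier ⇌ target + second chain carrier (K = 0.590, k = 1.40 × 10⁷ M⁻¹ h⁻¹, Ea = 29.0 kJ mol⁻¹, ΔH = 0 kJ mol⁻¹)
    substrate + second chain carrier → by-product + first chain carrier (k = 4.80 × 10⁶ M⁻¹ h⁻¹, Ea = 40.0 kJ mol⁻¹)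
    2 first chain carrier → ended chains A (k = 7.50 × 10⁷ M⁻¹ s⁻¹, Ea = 8.00 kJ mol⁻¹)
    2 second chain carrier → ended chains B (k = 5.00 × 10⁷ M⁻¹ s⁻¹, Ea = 15.0 kJ mol⁻¹)
    reagent ⇌ dormant form (K = 6.70, k = 2.40 h⁻¹, Ea = 89.0 kJ mol⁻¹, ΔH = −17.0 kJ mol⁻¹)
    target ⇌ isomer of the product (K = 0.650, k = 1.00 h⁻¹, Ea = 78.0 kJ mol⁻¹, ΔH = −90.0 kJ mol⁻¹)
    (constants at 0 °C)

In the flask, initiator stands at 0% of its charge and substrate at 68.8% after 40.0 h, which is a chain yield of 6.24. The same flask without the conversion of target into isomer of the product, both ways, gains 0 points from Wednesday's instead of 6.1 points, so that conversion is part of the reason for the gain, and the 9.40% of isomer lay in our gap. For the neighbour kept at 15 °C, the chain yield gives 69.0% substrate left; the computed flask holds 72%, with target 18.7%.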